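**Retrosynthetic overview**
1. The oxane atoms O1 and C2–C6, together with Cα (acrylate carbon on C2) and C1′ (first chain carbon on C5), are read as a 2-oxabicyclo[2.2.2]oct-5-ene. Its Cα=C1′ bridge can reach from C2 to C5 only across one face of the oxane, so cutting that bridge must leave the cis-2,5 pattern, (2R,5R), of rhopaloic acid B.
2. The key disconnection is C2–C3 and C4–C5: an inverse-electron-demand Diels–Alder reaction of methyl coumalate (O1, C2, Cα with its carboxyl carbon, C1′, C5, C6) with a vinyl ether (C3, C4). The two pyrone carbonyl groups lie 1,4 across the ring and cannot chelate one metal, so the absolute sense is taken from an (R)-1-phenylethyl group on the vinyl ether oxygen, a chiral stand-in for benzyl that is removed the same way.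
3. Ring order: pyrone ring (purchased) → cyclohexene ring closed in the cycloaddition (bridged lactone) → lactone C=O reduced to the C6 methylene (oxane complete, as bridged ether) → cyclohexene ring opened again by ozonolysis of Cα=C1′.
4. C4–O is removed by radical deoxygenation while no alkene is present. C1′–C2′ is then made from the C1′ iodide and lithiated farnesyl phenyl sulfone, followed by palladium-catalysed desulfonylation. The carboxyl carbon passes through these steps as a protected 1,2-diol.
5. Last come Cα alcohol → ketone → non-basic methylenation, then allylic alcohol → enal → acid.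

Key step: step 2

Numbering: target numbering is used in the text. In the bicyclic names C1 = target C2, C3 = C6, C4 = C5, C5 = C1′, C6 = Cα, C7 = C3, C8 = C4.

Assumption: the (R)-1-phenylethyl group is taken to react from its s-trans, C–H-eclipsed conformer with attack anti to phenyl (Si face of the vinyl ether). This sense must be confirmed on adduct 5 by crystal structure analysis. If it proves opposite, (S)-1-phenylethanol is used with otherwise identical chemistry.

**Step 1**
Reactants: 1 (R)-1-phenylethanol; 2 n-butyl vinyl ether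
Product: 3 (R)-1-phenylethyl vinyl ether
Conditions: Pd(OCOCF3)2 (1 mol %), 4,7-diphenyl-1,10-phenanthroline (1 mol %), Et3N (5 mol %), 2 (20 equiv, as solvent), 75 °C
Reagents that add atoms: none
Why: Palladium-catalysed transfer vinylation (transetherification of a vinyl ether) exchanges the alkoxy group at the vinylic carbon only, so the benzylic C–O bond of 1 and its R configuration are untouched, and the large excess of 2 drives the equilibrium.

**Step 2**
Reactants: 4 methyl coumalate; 3 (R)-1-phenylethyl vinyl ether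
Product: 5 methyl (1R,4R,8R)-3-oxo-8-[(1R)-1-phenylethoxy]-2-oxabicyclo[2.2.2]oct-5-ene-6-carboxylate (endo adduct)
Conditions: 3 (3 equiv), Yb(fod)3 (10 mol %), CH2Cl2 (2 M), 20–25 °C, dark, 3–5 d; chromatography, then crystallisation
Reagents that add atoms: none
Why: This is a concerted but asynchronous [4+2] cycloaddition with inverse electron demand, in which the nucleophilic CH2 terminus of 3 bonds to the most electrophilic pyrone carbon C6 (target C2) and the oxygen-bearing carbon bonds to pyrone C3 (target C5), the known behaviour of coumalates and other acceptor-substituted 2-pyrones toward alkyl vinyl ethers. One ring is closed, the cyclohexene C2–C3–C4–C5–C1′=Cα, by suprafacial addition across the pyrone diene, while the former O1–C6(=O) unit becomes the lactone bridge. C2 and C5 are bridgeheads, so their cis relation is fixed by the bicycle itself, and the endo transition state places the C4 alkoxy group syn to the new Cα=C1′ bridge. The absolute sense comes from the dienophile, since in the s-trans, C–H-eclipsed conformer of 3 the phenyl group covers the Re face and the pyrone should add to the Si face, the closest analogy being auxiliary-controlled additions of chiral 1-arylalkyl vinyl ethers to 3-sulfonyl- and 3-alkoxycarbonyl-2-pyrones. Whatever the level of induction, the facial and endo/exo isomers are diastereomers, so 5 can be brought to purity by chromatography and crystallisation. Room temperature and the mild oxophilic Yb(fod)3 should keep the vinyl ether from polymerising and the adduct from extruding CO2.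

**Step 3**
Reactants: 5 endo adduct
Product: 7 methyl (1R,4R,8R)-3-acetoxy-8-[(1R)-1-phenylethoxy]-2-oxabicyclo[2.2.2]oct-5-ene-6-carboxylate (C3 epimers), via aluminium hemiacetal 6 (not isolated)
Conditions: i-Bu2AlH (1.1 equiv), CH2Cl2, −78 °C; then pyridine, DMAP, Ac2O, −78 → −20 °C
Reagents that add atoms: acetic anhydride CC(=O)OC(C)=O; diisobutylaluminium hydride CC(C)C[AlH]CC(C)C (its aluminium stays only in 6)
Why: In this reductive acetylation of a lactone the strained, non-conjugated bridged lactone should take up hydride faster than the conjugated methyl ester, and the aluminium hemiacetal 6, stable at −78 °C, is acetylated in the flask so that the open hydroxy aldehyde (prone to loss of the C4 alkoxy group and aromatisation) is never released, the new acetal centre being of no consequence.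

**Step 4**
Reactants: 7 acetoxy acetal
Product: 8 methyl (1R,4S,8R)-8-[(1R)-1-phenylethoxy]-2-oxabicyclo[2.2.2]oct-5-ene-6-carboxylate (bridged ether)
Conditions: Et3SiH (5 equiv), BF3·OEt2 (1.5 equiv), CH2Cl2, −78 °C; Et3N quench at −78 °C
Reagents that add atoms: none
Why: In this ionic hydrogenation of an acetal acetate BF3 ionises only the anomeric acetate, the resulting O1=C6 oxocarbenium ion lies within a two-atom bridge (not at a bridgehead) and cannot lose the bridgehead proton at C5, and Et3SiH turns it into the C6 methylene, after which CO2 extrusion is no longer possible.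

**Step 5**
Reactants: 8 bridged ether
Product: 10 1-{(2R,4R,5S)-5-(hydroxymethyl)-4-[(1R)-1-phenylethoxy]oxan-2-yl}ethane-1,2-diol (all-cis oxane; Cα epimers), via keto aldehyde 9 (not isolated)
Conditions: O3, CH2Cl2–MeOH (4:1), −78 °C, stopped at first persistent blue, N2 purge; Me2S, −78 → 0 °C; NaBH4 (8 equiv), 0 °C → rt
Reagents that add atoms: ozone [O-][O+]=O
Why: Ozonolysis with reductive work-up cuts the Cα=C1′ bridge and frees the all-cis oxane; it has to follow step 4 because a formyl group next to the lactone carbonyl would make C5 an enolisable 1,3-dicarbonyl centre, the β-alkoxy aldehyde 9 is reduced at once before it can epimerise or eliminate, and borohydride takes the α-keto ester through the α-hydroxy ester to the 1,2-diol, whose Cα centre is erased in step 17.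

**Step 6**
Reactants: 10 triol
Product: 11 {(3S,4R,6R)-6-(2,2-dimethyl-1,3-dioxolan-4-yl)-4-[(1R)-1-phenylethoxy]oxan-3-yl}methanol
Conditions: 2,2-dimethoxypropane, PPTS (cat.), acetone, rt
Reagents that add atoms: 2,2-dimethoxypropane COC(C)(C)OC
Why: Acid-catalysed acetal exchange gives the five-membered dioxolane of the terminal 1,2-diol as the thermodynamic product and leaves the remote C1′ hydroxyl free, which stores the carboxyl carbon in a form that withstands the sulfonyl carbanion and LiHBEt3 used later, as a methyl ester would not.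

**Step 7**
Reactants: 11 acetonide alcohol
Product: 12 (3S,4R,6R)-6-(2,2-dimethyl-1,3-dioxolan-4-yl)-3-(hydroxymethyl)oxan-4-ol
Conditions: H2 (1–3 atm), Pd(OH)2/C, EtOAc, rt
Reagents that add atoms: none
Why: Catalytic hydrogenolysis of the secondary benzylic ether removes the auxiliary as ethylbenzene, and it is placed here because no alkene is present yet, whereas after step 13 it would saturate the triene.

**Step 8**
Reactants: 12 cis-1,3-diol
Product: 13 cis-fused cyclic thionocarbonate (1,3-dioxane-2-thione across O–C4 and O–C1′)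
Conditions: 1,1′-thiocarbonyldiimidazole (1.3 equiv), DMAP (cat.), THF, 65 °C
Reagents that add atoms: 1,1′-thiocarbonyldiimidazole S=C(n1ccnc1)n1ccnc1
Why: Thiocarbonyl transfer to a 1,3-diol closes a six-membered cyclic thionocarbonate, which is cis-fused and unstrained because the endo cycloaddition left the C4 hydroxyl and the C5 hydroxymethyl group on the same face.

**Step 9**
Reactants: 13 cyclic thionocarbonate
Product: 15 {(3S,6R)-6-(2,2-dimethyl-1,3-dioxolan-4-yl)oxan-3-yl}methanol (cis), via stannyl thiocarbonate 14 (not isolated)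
Conditions: Bu3SnH (2 equiv, slow addition), AIBN (0.2 equiv), toluene, 110 °C; then K2CO3 (cat.), MeOH, rt
Reagents that add atoms: tributyltin hydride CCCC[SnH](CCCC)CCCC (its tin stays only in 14)
Why: In this Barton–McCombie deoxygenation in its cyclic thionocarbonate form the tin radical adds to sulfur, the adduct radical fragments toward the more stable secondary C4 radical rather than the primary C1′ radical, hydrogen transfer gives 14 and methanolysis frees the C1′ alcohol; the step stands after ozonolysis because in the bicycle this radical would attack the acrylate bridge, and before chain attachment because with the chain in place it would be a 5-hexenyl radical closing 5-exo onto C3′=C4′.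

**Step 10**
Reactants: 15 primary alcohol
Product: 16 (2R,5R)-2-(2,2-dimethyl-1,3-dioxolan-4-yl)-5-(iodomethyl)oxane
Conditions: I2, PPh3, imidazole, CH2Cl2, 0 °C → rt
Reagents that add atoms: iodine II
Why: Appel-type iodination displaces the activated primary hydroxyl by SN2 at the non-stereogenic C1′, and the imidazole buffer protects the acetonide.

**Step 11**
Reactants: 17 (2E,6E)-farnesol
Product: 18 (2E,6E)-farnesyl bromide
Conditions: PBr3 (0.4 equiv), Et2O, 0 °C; used crude
Reagents that add atoms: phosphorus tribromide BrP(Br)Br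
Why: Bromination of a primary allylic alcohol with PBr3 at low temperature proceeds by SN2 displacement without allylic transposition or E/Z scrambling.

**Step 12**
Reactants: 18 farnesyl bromide
Product: 19 (2E,6E)-farnesyl phenyl sulfone
Conditions: PhSO2Na, DMF, rt
Reagents that add atoms: sodium benzenesulfinate [Na+].[O-]S(=O)c1ccccc1
Why: S-Alkylation of the ambident sulfinate anion by the soft allylic bromide (SN2) gives the primary allylic sulfone with both E alkenes intact.

**Step 13**
Reactants: 19 farnesyl phenyl sulfone; 16 iodide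
Product: 21 cis-oxane acetonide carrying CH2–CH(SO2Ph)–CH=C(CH3)– at C5 (C2′ epimers), via lithiated sulfone 20 (not isolated)
Conditions: 19 (1.3 equiv), n-BuLi (1.25 equiv), THF–DMPU, −78 °C; then 16, −78 → −20 °C
Reagents that add atoms: n-butyllithium [Li]CCCC (its lithium stays only in 20)
Why: α-Alkylation of a lithiated allylic sulfone by a primary iodide (SN2) forms C1′–C2′, α-attack being the normal regiochemistry of such anions, while the acetal and ether groups are inert and the new sulfone-bearing centre disappears in step 14.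

**Step 14**
Reactants: 21 coupled sulfone
Product: 22 (2R,5R)-2-(2,2-dimethyl-1,3-dioxolan-4-yl)-5-[(3E,7E)-4,8,12-trimethyltrideca-3,7,11-trien-1-yl]oxane
Conditions: PdCl2(dppp) (5 mol %), LiHBEt3 (3 equiv), THF, 0 °C
Reagents that add atoms: none
Why: In this palladium-catalysed hydride desulfonylation of an allylic sulfone, ionisation to the π-allyl complex and hydride delivery to the less substituted terminus C2′ should keep C3′=C4′ in place and E, and only ethers and an acetal are exposed to the borohydride.

**Step 15**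
Reactants: 22 acetonide
Product: 23 1-{(2R,5R)-5-[(3E,7E)-4,8,12-trimethyltrideca-3,7,11-trien-1-yl]oxan-2-yl}ethane-1,2-diol (Cα epimers)
Conditions: AcOH–THF–H2O (3:1:1), 40 °C
Reagents that add atoms: none
Why: Mild acid hydrolysis cleaves the dioxolane, and dilute acetic acid is too weak to protonate the trisubstituted alkenes.

**Step 16**
Reactants: 23 diol
Product: 24 primary TBS ether of 23
Conditions: TBSCl (1.05 equiv), imidazole, CH2Cl2, 0 °C
Reagents that add atoms: tert-butyldimethylsilyl chloride CC(C)(C)[Si](C)(C)Cl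
Why: Sterically controlled monosilylation takes the primary hydroxyl of the 1,2-diol and leaves the Cα hydroxyl free.

**Step 17**
Reactants: 24 secondary alcohol
Product: 25 2-(tert-butyldimethylsilyloxy)-1-{(2R,5R)-5-[(3E,7E)-4,8,12-trimethyltrideca-3,7,11-trien-1-yl]oxan-2-yl}ethan-1-one
Conditions: Dess–Martin periodinane, CH2Cl2, 0 °C → rt
Reagents that add atoms: none
Why: Dess–Martin oxidation under neutral, non-enolising conditions merges both Cα epimers into one ketone and leaves the now acidic C2–H untouched, which matters because the trans-2,5 isomer is the more stable one.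

**Step 18**
Reactants: 25 ketone
Product: 26 tert-butyldimethylsilyl ether of 2-{(2R,5R)-5-[(3E,7E)-4,8,12-trimethyltrideca-3,7,11-trien-1-yl]oxan-2-yl}prop-2-en-1-ol
Conditions: Zn, CH2Br2, TiCl4 (reagent pre-formed in THF, 0–5 °C); then 25, CH2Cl2, 0 °C → rt
Reagents that add atoms: dibromomethane BrCBr
Why: In the Lombardo–Takai methylenation the gem-dimetallic zinc/titanium reagent is nucleophilic but hardly basic, so the ketone should be methylenated without enolisation toward C2 (a phosphorus ylide could epimerise the cis oxane to the diequatorial trans isomer), and the silyl ether, ring ether and trisubstituted alkenes are unaffected.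

**Step 19**
Reactants: 26 allylic silyl ether
Product: 27 2-{(2R,5R)-5-[(3E,7E)-4,8,12-trimethyltrideca-3,7,11-trien-1-yl]oxan-2-yl}prop-2-en-1-ol
Conditions: Bu4NF, THF, 0 °C
Reagents that add atoms: none
Why: Fluoride-induced cleavage of the silyl ether frees the allylic alcohol without touching any other group.

**Step 20**
Reactants: 27 allylic alcohol
Product: 28 2-{(2R,5R)-5-[(3E,7E)-4,8,12-trimethyltrideca-3,7,11-trien-1-yl]oxan-2-yl}prop-2-enal
Conditions: activated MnO2 (excess), CH2Cl2, rt; used directly
Reagents that add atoms: none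
Why: Heterogeneous MnO2 oxidation is selective for the allylic alcohol under neutral conditions, so the isolated alkenes and C2 stay untouched.

**Step 21**
Reactants: 28 enal
Product: 29 rhopaloic acid B
Conditions: NaClO2, NaH2PO4, 2-methyl-2-butene (excess), t-BuOH–H2O, 0 °C → rt
Reagents that add atoms: sodium chlorite [Na+].[O-]Cl=O
Why: Pinnick oxidation converts the enal into the acrylic acid, the excess 2-methyl-2-butene traps hypochlorous acid before it can attack the triene, and the buffered medium leaves C2 and C5 as set in step 2.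

**Compound list**
1 | (R)-1-phenylethanol | C[C@@H](O)c1ccccc1 | starting material
2 | n-butyl vinyl ether | C=COCCCC | starting material
3 | (R)-1-phenylethyl vinyl ether | C=CO[C@H](C)c1ccccc1 | intermediate
4 | methyl coumalate (methyl 2-oxo-2H-pyran-5-carboxylate) | COC(=O)C1=COC(=O)C=C1 | starting material
5 | methyl (1R,4R,8R)-3-oxo-8-[(1R)-1-phenylethoxy]-2-oxabicyclo[2.2.2]oct-5-ene-6-carboxylate (endo; alkoxy syn to C5=C6) | COC(=O)C1=C[C@@H]2[C@H](O[C@H](C)c3ccccc3)C[C@H]1OC2=O | intermediate
6 | C3 diisobutylaluminium hemiacetal of 5 | COC(=O)C1=C[C@@H]2[C@H](O[C@H](C)c3ccccc3)C[C@H]1OC2O[Al](CC(C)C)CC(C)C | intermediate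
7 | methyl (1R,4R,8R)-3-acetoxy-8-[(1R)-1-phenylethoxy]-2-oxabicyclo[2.2.2]oct-5-ene-6-carboxylate (C3 epimers) | COC(=O)C1=C[C@@H]2[C@H](O[C@H](C)c3ccccc3)C[C@H]1OC2OC(C)=O | intermediate
8 | methyl (1R,4S,8R)-8-[(1R)-1-phenylethoxy]-2-oxabicyclo[2.2.2]oct-5-ene-6-carboxylate | COC(=O)C1=C[C@@H]2[C@H](O[C@H](C)c3ccccc3)C[C@H]1OC2 | intermediate
9 | methyl 2-{(2R,4R,5S)-5-formyl-4-[(1R)-1-phenylethoxy]oxan-2-yl}-2-oxoacetate (all-cis) | COC(=O)C(=O)[C@H]1C[C@@H](O[C@H](C)c2ccccc2)[C@@H](C=O)CO1 | intermediate
10 | 1-{(2R,4R,5S)-5-(hydroxymethyl)-4-[(1R)-1-phenylethoxy]oxan-2-yl}ethane-1,2-diol (Cα epimers) | OCC(O)[C@H]1C[C@@H](O[C@H](C)c2ccccc2)[C@@H](CO)CO1 | intermediate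
11 | {(3S,4R,6R)-6-(2,2-dimethyl-1,3-dioxolan-4-yl)-4-[(1R)-1-phenylethoxy]oxan-3-yl}methanol | CC1(C)OCC(O1)[C@H]2C[C@@H](O[C@H](C)c3ccccc3)[C@@H](CO)CO2 | intermediate
12 | (3S,4R,6R)-6-(2,2-dimethyl-1,3-dioxolan-4-yl)-3-(hydroxymethyl)oxan-4-ol | CC1(C)OCC(O1)[C@H]2C[C@@H](O)[C@@H](CO)CO2 | intermediate
13 | cis-fused cyclic thionocarbonate of 12 (O–C4 and O–C1′ joined through C=S) | CC1(C)OCC(O1)[C@H]2C[C@H]3OC(=S)OC[C@H]3CO2 | intermediate
14 | O-{[(3R,6R)-6-(2,2-dimethyl-1,3-dioxolan-4-yl)oxan-3-yl]methyl} S-(tributylstannyl) thiocarbonate | CC1(C)OCC(O1)[C@H]2CC[C@@H](COC(=O)S[Sn](CCCC)(CCCC)CCCC)CO2 | intermediate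
15 | {(3S,6R)-6-(2,2-dimethyl-1,3-dioxolan-4-yl)oxan-3-yl}methanol (cis) | CC1(C)OCC(O1)[C@H]2CC[C@@H](CO)CO2 | intermediate
16 | (2R,5R)-2-(2,2-dimethyl-1,3-dioxolan-4-yl)-5-(iodomethyl)oxane (cis) | CC1(C)OCC(O1)[C@H]2CC[C@@H](CI)CO2 | intermediate
17 | (2E,6E)-farnesol | CC(C)=CCC/C(C)=C/CC/C(C)=C/CO | starting material
18 | (2E,6E)-farnesyl bromide | CC(C)=CCC/C(C)=C/CC/C(C)=C/CBr | intermediate
19 | (2E,6E)-farnesyl phenyl sulfone | CC(C)=CCC/C(C)=C/CC/C(C)=C/CS(=O)(=O)c1ccccc1 | intermediate
20 | α-lithiated farnesyl phenyl sulfone | CC(C)=CCC/C(C)=C/CC/C(C)=C/C([Li])S(=O)(=O)c1ccccc1 | intermediate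
21 | cis-oxane acetonide with 2′-(phenylsulfonyl)homofarnesyl chain at C5 (C2′ and Cα epimers) | CC1(C)OCC(O1)[C@H]2CC[C@@H](CC(/C=C(\C)CC/C=C(\C)CCC=C(C)C)S(=O)(=O)c3ccccc3)CO2 | intermediate
22 | (2R,5R)-2-(2,2-dimethyl-1,3-dioxolan-4-yl)-5-[(3E,7E)-4,8,12-trimethyltrideca-3,7,11-trien-1-yl]oxane | CC1(C)OCC(O1)[C@H]2CC[C@@H](CC/C=C(\C)CC/C=C(\C)CCC=C(C)C)CO2 | intermediate
23 | 1-{(2R,5R)-5-[(3E,7E)-4,8,12-trimethyltrideca-3,7,11-trien-1-yl]oxan-2-yl}ethane-1,2-diol | OCC(O)[C@H]1CC[C@@H](CC/C=C(\C)CC/C=C(\C)CCC=C(C)C)CO1 | intermediate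
24 | primary tert-butyldimethylsilyl ether of 23 | CC(C)(C)[Si](C)(C)OCC(O)[C@H]1CC[C@@H](CC/C=C(\C)CC/C=C(\C)CCC=C(C)C)CO1 | intermediate
25 | α-silyloxy ketone (Cα=O) of the cis-(2R,5R)-oxane | CC(C)(C)[Si](C)(C)OCC(=O)[C@H]1CC[C@@H](CC/C=C(\C)CC/C=C(\C)CCC=C(C)C)CO1 | intermediate
26 | silyl-protected 2-substituted allylic alcohol (Cα=CH2) | CC(C)(C)[Si](C)(C)OCC(=C)[C@H]1CC[C@@H](CC/C=C(\C)CC/C=C(\C)CCC=C(C)C)CO1 | intermediate
27 | 2-{(2R,5R)-5-[(3E,7E)-4,8,12-trimethyltrideca-3,7,11-trien-1-yl]oxan-2-yl}prop-2-en-1-ol | OCC(=C)[C@H]1CC[C@@H](CC/C=C(\C)CC/C=C(\C)CCC=C(C)C)CO1 | intermediate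
28 | 2-{(2R,5R)-5-[(3E,7E)-4,8,12-trimethyltrideca-3,7,11-trien-1-yl]oxan-2-yl}prop-2-enal | O=CC(=C)[C@H]1CC[C@@H](CC/C=C(\C)CC/C=C(\C)CCC=C(C)C)CO1 | intermediate
29 | rhopaloic acid B, 2-{(2R,5R)-5-[(3E,7E)-4,8,12-trimethyltrideca-3,7,11-trien-1-yl]oxan-2-yl}prop-2-enoic acid | C=C(C(=O)O)[C@H]1CC[C@@H](CC/C=C(\C)CC/C=C(\C)CCC=C(C)C)CO1 | target

**Step count**
Total steps: 21. Longest linear sequence: 19 (steps 1–10 and 13–21). Steps 11–12 make the sulfone branch.

**Steps most likely to fail**

Step 2. The risks are insufficient discrimination between the two faces of the vinyl ether, incomplete separation of the diastereomeric adducts, and slow turnover at a temperature low enough to prevent loss of CO2. The fallback sets out from 4 and returns at 12. It gives up auxiliary control in favour of a racemic cycloaddition followed by resolution.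
- Compound 4 is combined with purchased benzyl vinyl ether under the conditions of step 2. The racemic endo adduct is resolved by preparative chromatography on a chiral stationary phase to give methyl (1R,4R,8R)-8-(benzyloxy)-3-oxo-2-oxabicyclo[2.2.2]oct-5-ene-6-carboxylate F1.
- Reductive acetylation through the aluminium hemiacetal F2 gives the benzyl-series acetoxy acetal F3.
- Silane reduction gives the benzyl-series bridged ether F4.
- Ozonolysis through the benzyl-series keto aldehyde F5, followed by borohydride, gives the benzyloxy triol F6.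
- Acetal exchange gives the benzyloxy acetonide alcohol F7, and hydrogenolysis of the benzyl ether under the conditions of step 7 gives 12.

Step 3. The risks are competing hydride delivery to the conjugated ester and breakdown of the strained aluminium hemiacetal before it is acetylated. The fallback sets out from 3 and returns at 10. It shields the ester sterically, so that hydride can be used in excess and for a shorter time.
- Purchased coumalic acid and tert-butyl 2,2,2-trichloroacetimidate (CH2Cl2, rt) give tert-butyl coumalate F8.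
- Cycloaddition with 3 as in step 2 gives the tert-butyl ester adduct F9.
- i-Bu2AlH, which leaves the hindered ester alone at −78 °C, gives the aluminium hemiacetal F10. Acetylation in the flask gives the tert-butyl ester acetoxy acetal F11.
- Et3SiH/BF3·OEt2 at −78 °C gives the tert-butyl ester bridged ether F12.
- Ozonolysis with Me2S gives the tert-butyl keto aldehyde F13, which LiBH4 in THF–MeOH reduces completely to 10.

Step 9. The risks are fragmentation of the thionocarbonate radical toward the primary side and hydrogen transfer before fragmentation. The fallback sets out from 12 and returns at 15. It handles the two hydroxyl groups one at a time.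
- TBDPSCl and imidazole silylate only the primary hydroxyl to give the C1′ tert-butyldiphenylsilyl ether F14.
- PhOC(S)Cl, pyridine and DMAP convert the C4 hydroxyl into the O-phenyl thionocarbonate F15.
- Bu3SnH and AIBN in toluene give the C4-deoxygenated silyl ether F16, and Bu4NF releases 15.

**Further compounds**
F1 | step 2 | methyl (1R,4R,8R)-8-(benzyloxy)-3-oxo-2-oxabicyclo[2.2.2]oct-5-ene-6-carboxylate | COC(=O)C1=C[C@@H]2[C@H](OCc3ccccc3)C[C@H]1OC2=O
F2 | step 2 | C3 diisobutylaluminium hemiacetal of F1 | COC(=O)C1=C[C@@H]2[C@H](OCc3ccccc3)C[C@H]1OC2O[Al](CC(C)C)CC(C)C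
F3 | step 2 | methyl (1R,4R,8R)-3-acetoxy-8-(benzyloxy)-2-oxabicyclo[2.2.2]oct-5-ene-6-carboxylate (C3 epimers) | COC(=O)C1=C[C@@H]2[C@H](OCc3ccccc3)C[C@H]1OC2OC(C)=O
F4 | step 2 | methyl (1R,4S,8R)-8-(benzyloxy)-2-oxabicyclo[2.2.2]oct-5-ene-6-carboxylate | COC(=O)C1=C[C@@H]2[C@H](OCc3ccccc3)C[C@H]1OC2
F5 | step 2 | methyl 2-[(2R,4R,5S)-4-(benzyloxy)-5-formyloxan-2-yl]-2-oxoacetate | COC(=O)C(=O)[C@H]1C[C@@H](OCc2ccccc2)[C@@H](C=O)CO1
F6 | step 2 | 1-[(2R,4R,5S)-4-(benzyloxy)-5-(hydroxymethyl)oxan-2-yl]ethane-1,2-diol (Cα epimers) | OCC(O)[C@H]1C[C@@H](OCc2ccccc2)[C@@H](CO)CO1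
F7 | step 2 | [(3S,4R,6R)-4-(benzyloxy)-6-(2,2-dimethyl-1,3-dioxolan-4-yl)oxan-3-yl]methanol | CC1(C)OCC(O1)[C@H]2C[C@@H](OCc3ccccc3)[C@@H](CO)CO2
F8 | step 3 | tert-butyl coumalate | CC(C)(C)OC(=O)C1=COC(=O)C=C1
F9 | step 3 | tert-butyl (1R,4R,8R)-3-oxo-8-[(1R)-1-phenylethoxy]-2-oxabicyclo[2.2.2]oct-5-ene-6-carboxylate | CC(C)(C)OC(=O)C1=C[C@@H]2[C@H](O[C@H](C)c3ccccc3)C[C@H]1OC2=O
F10 | step 3 | C3 diisobutylaluminium hemiacetal of F9 | CC(C)(C)OC(=O)C1=C[C@@H]2[C@H](O[C@H](C)c3ccccc3)C[C@H]1OC2O[Al](CC(C)C)CC(C)C
F11 | step 3 | tert-butyl (1R,4R,8R)-3-acetoxy-8-[(1R)-1-phenylethoxy]-2-oxabicyclo[2.2.2]oct-5-ene-6-carboxylate (C3 epimers) | CC(C)(C)OC(=O)C1=C[C@@H]2[C@H](O[C@H](C)c3ccccc3)C[C@H]1OC2OC(C)=O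
F12 | step 3 | tert-butyl (1R,4S,8R)-8-[(1R)-1-phenylethoxy]-2-oxabicyclo[2.2.2]oct-5-ene-6-carboxylate | CC(C)(C)OC(=O)C1=C[C@@H]2[C@H](O[C@H](C)c3ccccc3)C[C@H]1OC2
F13 | step 3 | tert-butyl 2-{(2R,4R,5S)-5-formyl-4-[(1R)-1-phenylethoxy]oxan-2-yl}-2-oxoacetate | CC(C)(C)OC(=O)C(=O)[C@H]1C[C@@H](O[C@H](C)c2ccccc2)[C@@H](C=O)CO1
F14 | step 9 | C1′ tert-butyldiphenylsilyl ether of 12 | CC1(C)OCC(O1)[C@H]2C[C@@H](O)[C@@H](CO[Si](c3ccccc3)(c4ccccc4)C(C)(C)C)CO2
F15 | step 9 | C4 O-phenyl thionocarbonate of F14 | CC1(C)OCC(O1)[C@H]2C[C@@H](OC(=S)Oc3ccccc3)[C@@H](CO[Si](c4ccccc4)(c5ccccc5)C(C)(C)C)CO2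
F16 | step 9 | tert-butyldiphenylsilyl ether of 15 | CC1(C)OCC(O1)[C@H]2CC[C@@H](CO[Si](c3ccccc3)(c4ccccc4)C(C)(C)C)CO2
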